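Ring A holds an aldol motif: the C4–C5 bond joins the tertiary carbinol C4 to C5, the α-carbon of the C7 carboxyl, with the hydroxyl cis to C7 and C5/C6 cis. Everything rests on cutting that bond while C7 and C10 (the carbon on C6) are tied in a five-membered lactone. The precursor is thus a 4-substituted butenolide (C5, C6, C7, C10) carrying the preset C1 stereocentre and, through C2–C3, the C4 ketone. In one operation a chiral copper hydride reduces C6 and the lactone enolate closes ring A onto the ketone, fixing C4, C5 and C6. Ring C then grows from the lactone by ring-closing metathesis; the ring B acid, made from (S)-cryptone, is attached last.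

Key step: step 7

Atom labels: ring A = C1 (CH bearing isopropyl), C2, C3, C4 (carbinol), C5, C6; C7 = carboxyl carbon on C5; C10 = carbon on C6; C11 = OCH2 on C4; ring C also holds C12 (OCH2), C8 (alkene carbon) and its carboxyl C9; ring B is the cyclohexene of the acyl group.
Assumption: the (S)-prolinol catalyst gives the 2S aldehydes and (R)-p-Tol-BINAP is the ligand matched with C1; if either sense proves opposite, the antipodal catalyst or ligand is used and nothing else changes.

Step 1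
Reactants: 1 4-methoxybenzyl alcohol; 2 2-chloro-N-methoxy-N-methylacetamide
Product: 3 N-methoxy-2-[(4-methoxyphenyl)methoxy]-N-methylacetamide
Conditions: NaH, THF, 0 °C → rt
Reagents that add atoms: none
Why: Williamson ether synthesis, in which the sodium alkoxide of 1 displaces the activated α-chloride of 2 while the N-methoxy-N-methylamide resists alkoxide at this temperature.

Step 2
Reactants: 3 N-methoxy-2-[(4-methoxyphenyl)methoxy]-N-methylacetamide; 4 vinylmagnesium bromide
Product: 5 1-[(4-methoxyphenyl)methoxy]but-3-en-2-one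
Conditions: THF, −78 → 0 °C; inverse quench into cold 1 M HCl
Reagents that add atoms: none
Why: Ketone synthesis from an N-methoxy-N-methylamide, where the chelated magnesium adduct blocks a second addition and the acidic inverse quench keeps the released amine from adding to the enone.

Step 3
Reactants: 6 3-methylbutanal; 5 1-[(4-methoxyphenyl)methoxy]but-3-en-2-one
Product: 7 (2S)-6-[(4-methoxyphenyl)methoxy]-5-oxo-2-(propan-2-yl)hexanal
Conditions: (S)-α,α-diphenylprolinol trimethylsilyl ether (10 mol%), ethyl 3,4-dihydroxybenzoate (20 mol%), CH2Cl2, 4 °C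
Reagents that add atoms: none
Why: Enamine-catalysed Michael addition of an aldehyde to a vinyl ketone, in which the diphenyl(silyloxy)methyl group shields one face of the E-enamine so that the C1–C2 bond forms on the open face and C1 should be set as S.

Step 4
Reactants: 7 (2S)-6-[(4-methoxyphenyl)methoxy]-5-oxo-2-(propan-2-yl)hexanal; 8 ethyl diazoacetate
Product: 9 ethyl (4S)-8-[(4-methoxyphenyl)methoxy]-3,7-dioxo-4-(propan-2-yl)octanoate
Conditions: SnCl2 (10 mol%), CH2Cl2, rt
Reagents that add atoms: none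
Why: Roskamp homologation, in which the tin-activated aldehyde adds the diazo ester and a 1,2-hydride shift with loss of nitrogen gives the β-keto ester (C5 and C7 now on C6), the ketone being inert to this mild Lewis acid and C1 safe because no base is present.

Step 5
Reactants: 9 ethyl (4S)-8-[(4-methoxyphenyl)methoxy]-3,7-dioxo-4-(propan-2-yl)octanoate
Product: 10 ethyl (2Z,4S)-8-[(4-methoxyphenyl)methoxy]-7-oxo-4-(propan-2-yl)-3-{[(trifluoromethyl)sulfonyl]oxy}oct-2-enoate
Conditions: Tf2O, LiOTf, Et3N, CH2Cl2, −78 → 0 °C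
Reagents that add atoms: trifluoromethanesulfonic anhydride, O=S(=O)(OS(=O)(=O)C(F)(F)F)C(F)(F)F
Why: Stereoselective enol triflation of a β-keto ester, in which only the doubly activated C5 is enolised, the lithium-chelated Z-enolate is trapped on oxygen faster than it can add to the C4 ketone, and the triflate ends cis to the ester.

Step 6
Reactants: 10 ethyl (2Z,4S)-8-[(4-methoxyphenyl)methoxy]-7-oxo-4-(propan-2-yl)-3-{[(trifluoromethyl)sulfonyl]oxy}oct-2-enoate
Product: 12 4-[(3S)-7-[(4-methoxyphenyl)methoxy]-2-methyl-6-oxoheptan-3-yl]furan-2(5H)-one (the butenolide precursor), via hydroxymethyl enoate 11 (not isolated)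
Conditions: (tributylstannyl)methanol, Pd(PPh3)4 (5 mol%), LiCl, 1,4-dioxane, 80 °C; then PPTS (cat.), rt
Reagents that add atoms: (tributylstannyl)methanol, OC[Sn](CCCC)(CCCC)CCCC
Why: Stille hydroxymethylation of the enol triflate with retention of geometry, after which the Z γ-hydroxy enoate 11 lactonises to the butenolide while the ketone is a spectator.

Step 7
Reactants: 12 4-[(3S)-7-[(4-methoxyphenyl)methoxy]-2-methyl-6-oxoheptan-3-yl]furan-2(5H)-one
Product: 14 (3aS,4S,7R,7aS)-7-hydroxy-7-{[(4-methoxyphenyl)methoxy]methyl}-4-(propan-2-yl)-3a,4,5,6,7,7a-hexahydro-2-benzofuran-1(3H)-one (cis-fused ring A γ-lactone), via silyl ether 13 (not isolated)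
Conditions: Cu(OAc)2·H2O (5 mol%), (R)-p-Tol-BINAP (5.5 mol%), 1,1,3,3-tetramethyldisiloxane, THF, 0 °C → rt; then 1 M HCl, THF, 0 °C
Reagents that add atoms: none
Why: Cu(OAc)2 and the silane give the ligated copper hydride, which delivers hydride to C6 of the butenolide and leaves a copper enolate at C5 that adds to the tethered C4 ketone before the silane converts the copper alkoxide into silyl ether 13 and returns the hydride. The reaction type is the known copper hydride reductive aldol cyclisation of a β,β-disubstituted conjugate acceptor onto a ketone, here joined to the known asymmetric conjugate reduction of β-substituted butenolides. Ring A closes in a 6-(enolexo)-exo-trig aldol. C6 is set by the face of hydride delivery, for which the ligand antipode matched with C1 is used and which the substrate supports (attack anti to isopropyl in the rotamer with C1–H eclipsing C5=C6 puts C10 trans to isopropyl); C5 follows because the three-atom tether reaches the planar lactone enolate only from the face that carries C1, hence the cis fusion; C4 is set in a chair with isopropyl equatorial in which copper ties the C7 enolate oxygen to the ketone oxygen, so the new hydroxyl lands on the side of C7 and C11 on the other. The step needs 1,4-reduction to outrun 1,2-reduction of the α-alkoxy ketone and needs the enolate at C5 only: bisphosphine copper hydrides prefer the conjugate acceptor, and because no base is used the more acidic ketone is never enolised.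

Step 8
Reactants: 15 2-(bromomethyl)prop-2-enoic acid; 16 2-(trimethylsilyl)ethanol
Product: 17 2-(trimethylsilyl)ethyl 2-(bromomethyl)prop-2-enoate
Conditions: DCC, DMAP (5 mol%), CH2Cl2, 0 °C
Reagents that add atoms: none
Why: Steglich esterification of a primary alcohol, fast enough at 0 °C that the allylic bromide is not displaced.

Step 9
Reactants: 14 the cis-fused ring A γ-lactone; 17 2-(trimethylsilyl)ethyl 2-(bromomethyl)prop-2-enoate
Product: 19 2-{[2-(trimethylsilyl)ethoxy]carbonyl}prop-2-en-1-yl (1S,2R,5S,6S)-2-hydroxy-6-(hydroxymethyl)-2-{[(4-methoxyphenyl)methoxy]methyl}-5-(propan-2-yl)cyclohexane-1-carboxylate, via potassium carboxylate 18 (not isolated)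
Conditions: KOH (1.05 equiv), MeOH/H2O, rt; evaporate; then 17, DMF, 0 °C → rt; crude product used at once
Reagents that add atoms: potassium hydroxide, [K+].[OH-]
Why: Lactone saponification followed by O-alkylation of the carboxylate with an allylic bromide (SN2 and SN2′ give the same ester), which frees the C10 hydroxyl and puts C12, C8 and the protected C9 carboxyl on the C7 carboxylate in the same flask.

Step 10
Reactants: 19 the γ-hydroxy ester
Product: 20 2-{[2-(trimethylsilyl)ethoxy]carbonyl}prop-2-en-1-yl (1S,2R,5S,6S)-6-formyl-2-hydroxy-2-{[(4-methoxyphenyl)methoxy]methyl}-5-(propan-2-yl)cyclohexane-1-carboxylate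
Conditions: Dess–Martin periodinane, NaHCO3, CH2Cl2, 0 °C → rt
Reagents that add atoms: none
Why: Dess–Martin oxidation of the primary C10 alcohol under buffered conditions, where the tertiary C4 alcohol cannot react and C6 keeps its configuration because the formyl group is already trans to isopropyl (equatorial).

Step 11
Reactants: 20 the C10 aldehyde
Product: 21 2-{[2-(trimethylsilyl)ethoxy]carbonyl}prop-2-en-1-yl (1S,2R,5S,6S)-6-ethenyl-2-hydroxy-2-{[(4-methoxyphenyl)methoxy]methyl}-5-(propan-2-yl)cyclohexane-1-carboxylate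
Conditions: Zn, CH2I2, Ti(OiPr)4, THF, rt
Reagents that add atoms: diiodomethane, ICI
Why: Takai methylenation, whose non-basic gem-dimetallic reagent is selective for aldehydes and so leaves both esters, the acrylate and the α-stereocentre C6 alone.

Step 12
Reactants: 21 the C6 vinyl acrylate ester
Product: 22 2-(trimethylsilyl)ethyl (5aR,6S,9R,9aS)-9-hydroxy-9-{[(4-methoxyphenyl)methoxy]methyl}-1-oxo-6-(propan-2-yl)-1,3,5a,6,7,8,9,9a-octahydro-2-benzoxepine-4-carboxylate (rings A and C)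
Conditions: second-generation Hoveyda–Grubbs catalyst RuCl2(1,3-dimesitylimidazolidin-2-ylidene)(=CH-C6H4-2-OiPr) (10 mol%), toluene (2 mM), 80 °C
Reagents that add atoms: none
Why: Ring-closing metathesis, in which the catalyst loads on the C6 vinyl group and closes onto the 1,1-disubstituted acrylate held near by the cis C5/C6 arrangement, the ring forcing C6 and C12 cis on the new C8=C10 bond.

Step 13
Reactants: 22 the ring A/ring C lactone 4-methoxybenzyl ether
Product: 23 2-(trimethylsilyl)ethyl (5aR,6S,9R,9aS)-9-hydroxy-9-(hydroxymethyl)-1-oxo-6-(propan-2-yl)-1,3,5a,6,7,8,9,9a-octahydro-2-benzoxepine-4-carboxylate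
Conditions: DDQ, CH2Cl2/pH 7 phosphate buffer (10:1), 0 °C → rt
Reagents that add atoms: none
Why: Oxidative cleavage of the 4-methoxybenzyl ether (hydride abstraction, then hydrolysis of the oxocarbenium ion), where water keeps the neighbouring C4 hydroxyl from closing an acetal and the esters and conjugated alkene are inert.

Step 14
Reactants: 6 3-methylbutanal; 24 but-3-en-2-one
Product: 25 (2S)-5-oxo-2-(propan-2-yl)hexanal
Conditions: (S)-α,α-diphenylprolinol trimethylsilyl ether (5 mol%), ethyl 3,4-dihydroxybenzoate (20 mol%), neat, 4 °C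
Reagents that add atoms: none
Why: The same enamine-catalysed Michael addition as in step 3, so the isopropyl-bearing carbon of ring B should be set with the same sense (S).

Step 15
Reactants: 25 (2S)-5-oxo-2-(propan-2-yl)hexanal
Product: 26 (4S)-4-(propan-2-yl)cyclohex-2-en-1-one ((S)-cryptone)
Conditions: LiOH (10 mol%), iPrOH, rt
Reagents that add atoms: none
Why: Intramolecular aldol condensation of the methyl ketone onto the aldehyde (6-(enolexo)-exo-trig, then E1cB loss of water), the stereocentre becoming the γ-carbon of the enone, which this weak base does not deprotonate.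

Step 16
Reactants: 26 (S)-cryptone; 4 vinylmagnesium bromide
Product: 28 (3S,4S)-3-ethenyl-4-(propan-2-yl)cyclohex-1-en-1-yl trifluoromethanesulfonate, via magnesium enolate 27 (not isolated)
Conditions: CuBr·SMe2 (10 mol%), THF, −78 → −40 °C; then N-(5-chloropyridin-2-yl)-1,1,1-trifluoro-N-[(trifluoromethyl)sulfonyl]methanesulfonamide, −78 °C → rt
Reagents that add atoms: N-(5-chloropyridin-2-yl)-1,1,1-trifluoro-N-[(trifluoromethyl)sulfonyl]methanesulfonamide, O=S(=O)(N(c1ccc(Cl)cn1)S(=O)(=O)C(F)(F)F)C(F)(F)F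
Why: Copper-catalysed conjugate addition of the vinyl Grignard reagent anti to the adjacent isopropyl group sets the trans relationship of ring B, and O-triflation of the regiodefined enolate fixes the ring B double bond.

Step 17
Reactants: 28 the dienyl triflate
Product: 29 (3S,4S)-3-formyl-4-(propan-2-yl)cyclohex-1-en-1-yl trifluoromethanesulfonate
Conditions: OsO4 (2 mol%), NaIO4, 2,6-lutidine, 1,4-dioxane/H2O (3:1), rt
Reagents that add atoms: osmium tetroxide (catalytic oxygen carrier), O=[Os](=O)(=O)=O; sodium periodate (terminal oxygen source), [Na+].[O-]I(=O)(=O)=O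
Why: Johnson–Lemieux cleavage, in which osmium tetroxide dihydroxylates the electron-rich vinyl group and not the electron-poor enol triflate, periodate cleaves the diol, and the trans aldehyde is also the more stable epimer.

Step 18
Reactants: 29 the formyl triflate; 30 methyl (triphenylphosphoranylidene)acetate
Product: 32 methyl (2Z)-2-bromo-3-[(1S,6S)-6-(propan-2-yl)-3-{[(trifluoromethyl)sulfonyl]oxy}cyclohex-2-en-1-yl]prop-2-enoate, via bromo ylide 31 (not isolated)
Conditions: NBS, CH2Cl2, −20 °C; then 29, −20 °C → rt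
Reagents that add atoms: N-bromosuccinimide, O=C1CCC(=O)N1Br
Why: Wittig olefination with a stabilised α-bromo ylide made in the flask by bromination of 30, which is neutral (no epimerisation of the aldehyde) and places the ester trans to the ring, i.e. the Z bromo enoate.

Step 19
Reactants: 32 the bromo enoate triflate
Product: 33 methyl (2E)-2-(hydroxymethyl)-3-[(1S,6S)-3-(hydroxymethyl)-6-(propan-2-yl)cyclohex-2-en-1-yl]prop-2-enoate
Conditions: (tributylstannyl)methanol (2.6 equiv), Pd(PPh3)4 (10 mol%), LiCl, 1,4-dioxane, 90 °C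
Reagents that add atoms: (tributylstannyl)methanol, OC[Sn](CCCC)(CCCC)CCCC
Why: Twofold Stille hydroxymethylation, in which the alkenyl bromide and the alkenyl triflate both take up a CH2OH group with retention, so both primary alcohols of ring B arrive together and the side-chain geometry is carried over as E.

Step 20
Reactants: 33 the diol ester
Product: 34 methyl (2E)-2-{[(tert-butyldimethylsilyl)oxy]methyl}-3-[(1S,6S)-3-{[(tert-butyldimethylsilyl)oxy]methyl}-6-(propan-2-yl)cyclohex-2-en-1-yl]prop-2-enoate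
Conditions: TBSCl, imidazole, DMF, 0 °C → rt
Reagents that add atoms: tert-butyldimethylsilyl chloride, CC(C)(C)[Si](C)(C)Cl
Why: Standard silylation of two unhindered primary allylic alcohols.

Step 21
Reactants: 34 the bis-silyl ether ester
Product: 35 (2E)-2-{[(tert-butyldimethylsilyl)oxy]methyl}-3-[(1S,6S)-3-{[(tert-butyldimethylsilyl)oxy]methyl}-6-(propan-2-yl)cyclohex-2-en-1-yl]prop-2-enoic acid (ring B acid)
Conditions: LiOH·H2O, THF/MeOH/H2O, 40 °C; then 1 M HCl to pH 4
Reagents that add atoms: lithium hydroxide, [Li+].[OH-]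
Why: Saponification of the methyl ester, which primary silyl ethers survive and which cannot move the trisubstituted alkene.

Step 22
Reactants: 23 the C11 alcohol (rings A and C); 35 the ring B acid
Product: 37 2-(trimethylsilyl)ethyl (5aR,6S,9R,9aS)-9-({[(2E)-2-{[(tert-butyldimethylsilyl)oxy]methyl}-3-[(1S,6S)-3-{[(tert-butyldimethylsilyl)oxy]methyl}-6-(propan-2-yl)cyclohex-2-en-1-yl]prop-2-enoyl]oxy}methyl)-9-hydroxy-1-oxo-6-(propan-2-yl)-1,3,5a,6,7,8,9,9a-octahydro-2-benzoxepine-4-carboxylate, via mixed anhydride 36 (not isolated)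
Conditions: 2,4,6-trichlorobenzoyl chloride, Et3N, THF, rt; then 23, DMAP, toluene, rt
Reagents that add atoms: none
Why: Yamaguchi esterification, in which the preformed mixed anhydride acylates the primary C11 hydroxyl quickly, the tertiary C4 hydroxyl being too hindered to compete, so that C11–OH has no time to attack the ring C lactone.

Step 23
Reactants: 37 the fully protected ester
Product: 38 (5aR,6S,9R,9aS)-9-hydroxy-9-({[(2E)-2-(hydroxymethyl)-3-[(1S,6S)-3-(hydroxymethyl)-6-(propan-2-yl)cyclohex-2-en-1-yl]prop-2-enoyl]oxy}methyl)-1-oxo-6-(propan-2-yl)-1,3,5a,6,7,8,9,9a-octahydro-2-benzoxepine-4-carboxylic acid (target)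
Conditions: TBAF, AcOH (1:1), THF, 0 °C → rt; aqueous work-up at pH 3
Reagents that add atoms: none
Why: Fluoride-induced cleavage of both silyl ethers and β-elimination of the 2-(trimethylsilyl)ethyl ester, buffered with acetic acid so that no free alkoxide can cause acyl migration or lactone opening.

Compound list
1 | 4-methoxybenzyl alcohol | COc1ccc(CO)cc1 | starting material
2 | 2-chloro-N-methoxy-N-methylacetamide | CON(C)C(=O)CCl | starting material
3 | N-methoxy-2-[(4-methoxyphenyl)methoxy]-N-methylacetamide | CON(C)C(=O)COCc1ccc(OC)cc1 | intermediate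
4 | vinylmagnesium bromide | C=C[Mg]Br | starting material
5 | 1-[(4-methoxyphenyl)methoxy]but-3-en-2-one | C=CC(=O)COCc1ccc(OC)cc1 | intermediate
6 | 3-methylbutanal | CC(C)CC=O | starting material
7 | (2S)-6-[(4-methoxyphenyl)methoxy]-5-oxo-2-(propan-2-yl)hexanal | O=C[C@H](C(C)C)CCC(=O)COCc1ccc(OC)cc1 | intermediate
8 | ethyl diazoacetate | CCOC(=O)C=[N+]=[N-] | starting material
9 | ethyl (4S)-8-[(4-methoxyphenyl)methoxy]-3,7-dioxo-4-(propan-2-yl)octanoate | CCOC(=O)CC(=O)[C@H](C(C)C)CCC(=O)COCc1ccc(OC)cc1 | intermediate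
10 | ethyl (2Z,4S)-8-[(4-methoxyphenyl)methoxy]-7-oxo-4-(propan-2-yl)-3-{[(trifluoromethyl)sulfonyl]oxy}oct-2-enoate | CCOC(=O)/C=C(\OS(=O)(=O)C(F)(F)F)[C@H](C(C)C)CCC(=O)COCc1ccc(OC)cc1 | intermediate
11 | ethyl (2Z,4S)-3-(hydroxymethyl)-8-[(4-methoxyphenyl)methoxy]-7-oxo-4-(propan-2-yl)oct-2-enoate | CCOC(=O)/C=C(\CO)[C@H](C(C)C)CCC(=O)COCc1ccc(OC)cc1 | intermediate
12 | 4-[(3S)-7-[(4-methoxyphenyl)methoxy]-2-methyl-6-oxoheptan-3-yl]furan-2(5H)-one | CC(C)[C@H](CCC(=O)COCc1ccc(OC)cc1)C1=CC(=O)OC1 | intermediate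
13 | (3aS,4S,7R,7aS)-7-{[(4-methoxyphenyl)methoxy]methyl}-4-(propan-2-yl)-7-[(1,1,3,3-tetramethyldisiloxanyl)oxy]-3a,4,5,6,7,7a-hexahydro-2-benzofuran-1(3H)-one | CC(C)[C@@H]1CC[C@](O[Si](C)(C)O[SiH](C)C)(COCc3ccc(OC)cc3)[C@H]2C(=O)OC[C@@H]12 | intermediate
14 | (3aS,4S,7R,7aS)-7-hydroxy-7-{[(4-methoxyphenyl)methoxy]methyl}-4-(propan-2-yl)-3a,4,5,6,7,7a-hexahydro-2-benzofuran-1(3H)-one | CC(C)[C@@H]1CC[C@](O)(COCc3ccc(OC)cc3)[C@H]2C(=O)OC[C@@H]12 | intermediate
15 | 2-(bromomethyl)prop-2-enoic acid | C=C(CBr)C(=O)O | starting material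
16 | 2-(trimethylsilyl)ethanol | C[Si](C)(C)CCO | starting material
17 | 2-(trimethylsilyl)ethyl 2-(bromomethyl)prop-2-enoate | C=C(CBr)C(=O)OCC[Si](C)(C)C | intermediate
18 | potassium (1S,2R,5S,6S)-2-hydroxy-6-(hydroxymethyl)-2-{[(4-methoxyphenyl)methoxy]methyl}-5-(propan-2-yl)cyclohexane-1-carboxylate | CC(C)[C@@H]1CC[C@](O)(COCc2ccc(OC)cc2)[C@@H](C(=O)[O-])[C@H]1CO.[K+] | intermediate
19 | 2-{[2-(trimethylsilyl)ethoxy]carbonyl}prop-2-en-1-yl (1S,2R,5S,6S)-2-hydroxy-6-(hydroxymethyl)-2-{[(4-methoxyphenyl)methoxy]methyl}-5-(propan-2-yl)cyclohexane-1-carboxylate | CC(C)[C@@H]1CC[C@](O)(COCc2ccc(OC)cc2)[C@@H](C(=O)OCC(=C)C(=O)OCC[Si](C)(C)C)[C@H]1CO | intermediate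
20 | 2-{[2-(trimethylsilyl)ethoxy]carbonyl}prop-2-en-1-yl (1S,2R,5S,6S)-6-formyl-2-hydroxy-2-{[(4-methoxyphenyl)methoxy]methyl}-5-(propan-2-yl)cyclohexane-1-carboxylate | CC(C)[C@@H]1CC[C@](O)(COCc2ccc(OC)cc2)[C@@H](C(=O)OCC(=C)C(=O)OCC[Si](C)(C)C)[C@H]1C=O | intermediate
21 | 2-{[2-(trimethylsilyl)ethoxy]carbonyl}prop-2-en-1-yl (1S,2R,5S,6S)-6-ethenyl-2-hydroxy-2-{[(4-methoxyphenyl)methoxy]methyl}-5-(propan-2-yl)cyclohexane-1-carboxylate | CC(C)[C@@H]1CC[C@](O)(COCc2ccc(OC)cc2)[C@@H](C(=O)OCC(=C)C(=O)OCC[Si](C)(C)C)[C@H]1C=C | intermediate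
22 | 2-(trimethylsilyl)ethyl (5aR,6S,9R,9aS)-9-hydroxy-9-{[(4-methoxyphenyl)methoxy]methyl}-1-oxo-6-(propan-2-yl)-1,3,5a,6,7,8,9,9a-octahydro-2-benzoxepine-4-carboxylate | CC(C)[C@@H]1CC[C@](O)(COCc3ccc(OC)cc3)[C@H]2C(=O)OCC(C(=O)OCC[Si](C)(C)C)=C[C@@H]12 | intermediate
23 | 2-(trimethylsilyl)ethyl (5aR,6S,9R,9aS)-9-hydroxy-9-(hydroxymethyl)-1-oxo-6-(propan-2-yl)-1,3,5a,6,7,8,9,9a-octahydro-2-benzoxepine-4-carboxylate | CC(C)[C@@H]1CC[C@](O)(CO)[C@H]2C(=O)OCC(C(=O)OCC[Si](C)(C)C)=C[C@@H]12 | intermediate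
24 | but-3-en-2-one | CC(=O)C=C | starting material
25 | (2S)-5-oxo-2-(propan-2-yl)hexanal | O=C[C@H](C(C)C)CCC(C)=O | intermediate
26 | (4S)-4-(propan-2-yl)cyclohex-2-en-1-one | CC(C)[C@@H]1CCC(=O)C=C1 | intermediate
27 | bromomagnesium (3S,4S)-3-ethenyl-4-(propan-2-yl)cyclohex-1-en-1-olate | C=C[C@@H]1C=C(O[Mg]Br)CC[C@H]1C(C)C | intermediate
28 | (3S,4S)-3-ethenyl-4-(propan-2-yl)cyclohex-1-en-1-yl trifluoromethanesulfonate | C=C[C@@H]1C=C(OS(=O)(=O)C(F)(F)F)CC[C@H]1C(C)C | intermediate
29 | (3S,4S)-3-formyl-4-(propan-2-yl)cyclohex-1-en-1-yl trifluoromethanesulfonate | O=C[C@@H]1C=C(OS(=O)(=O)C(F)(F)F)CC[C@H]1C(C)C | intermediate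
30 | methyl (triphenylphosphoranylidene)acetate | COC(=O)C=P(c1ccccc1)(c1ccccc1)c1ccccc1 | starting material
31 | methyl bromo(triphenylphosphoranylidene)acetate | COC(=O)C(Br)=P(c1ccccc1)(c1ccccc1)c1ccccc1 | intermediate
32 | methyl (2Z)-2-bromo-3-[(1S,6S)-6-(propan-2-yl)-3-{[(trifluoromethyl)sulfonyl]oxy}cyclohex-2-en-1-yl]prop-2-enoate | COC(=O)/C(Br)=C/[C@@H]1C=C(OS(=O)(=O)C(F)(F)F)CC[C@H]1C(C)C | intermediate
33 | methyl (2E)-2-(hydroxymethyl)-3-[(1S,6S)-3-(hydroxymethyl)-6-(propan-2-yl)cyclohex-2-en-1-yl]prop-2-enoate | COC(=O)/C(CO)=C/[C@@H]1C=C(CO)CC[C@H]1C(C)C | intermediate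
34 | methyl (2E)-2-{[(tert-butyldimethylsilyl)oxy]methyl}-3-[(1S,6S)-3-{[(tert-butyldimethylsilyl)oxy]methyl}-6-(propan-2-yl)cyclohex-2-en-1-yl]prop-2-enoate | COC(=O)/C(CO[Si](C)(C)C(C)(C)C)=C/[C@@H]1C=C(CO[Si](C)(C)C(C)(C)C)CC[C@H]1C(C)C | intermediate
35 | (2E)-2-{[(tert-butyldimethylsilyl)oxy]methyl}-3-[(1S,6S)-3-{[(tert-butyldimethylsilyl)oxy]methyl}-6-(propan-2-yl)cyclohex-2-en-1-yl]prop-2-enoic acid | OC(=O)/C(CO[Si](C)(C)C(C)(C)C)=C/[C@@H]1C=C(CO[Si](C)(C)C(C)(C)C)CC[C@H]1C(C)C | intermediate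
36 | mixed anhydride of 35 with 2,4,6-trichlorobenzoic acid | O=C(OC(=O)c1c(Cl)cc(Cl)cc1Cl)/C(CO[Si](C)(C)C(C)(C)C)=C/[C@@H]1C=C(CO[Si](C)(C)C(C)(C)C)CC[C@H]1C(C)C | intermediate
37 | 2-(trimethylsilyl)ethyl (5aR,6S,9R,9aS)-9-({[(2E)-2-{[(tert-butyldimethylsilyl)oxy]methyl}-3-[(1S,6S)-3-{[(tert-butyldimethylsilyl)oxy]methyl}-6-(propan-2-yl)cyclohex-2-en-1-yl]prop-2-enoyl]oxy}methyl)-9-hydroxy-1-oxo-6-(propan-2-yl)-1,3,5a,6,7,8,9,9a-octahydro-2-benzoxepine-4-carboxylate | CC(C)[C@@H]1CC[C@](O)(COC(=O)/C(=C/[C@@H]2C=C(CO[Si](C)(C)C(C)(C)C)CC[C@H]2C(C)C)CO[Si](C)(C)C(C)(C)C)[C@H]2C(=O)OCC(C(=O)OCC[Si](C)(C)C)=C[C@@H]12 | intermediate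
38 | (5aR,6S,9R,9aS)-9-hydroxy-9-({[(2E)-2-(hydroxymethyl)-3-[(1S,6S)-3-(hydroxymethyl)-6-(propan-2-yl)cyclohex-2-en-1-yl]prop-2-enoyl]oxy}methyl)-1-oxo-6-(propan-2-yl)-1,3,5a,6,7,8,9,9a-octahydro-2-benzoxepine-4-carboxylic acid | CC(C)[C@@H]1CC[C@](O)(COC(=O)/C(=C/[C@@H]2C=C(CO)CC[C@H]2C(C)C)CO)[C@H]2C(=O)OCC(C(=O)O)=C[C@@H]12 | target

Total step count: 23. Longest linear sequence: 14 steps (steps 1–7, 9–13, 22, 23).

Steps most likely to fail

Step 7. Hydride may go to the α-alkoxy ketone instead of the butenolide, may reach C6 from the wrong face, or the enolate may be silylated before it closes ring A. The fallback separates reduction and aldol and forms the enolate by another mechanism; it sets out from 12 and comes back at 14. The ketone of 12 is masked with 1,2-bis(trimethylsilyloxy)ethane and catalytic TMSOTf as dioxolane F1. The butenolide is then reduced at C6 with the same copper hydride in the presence of tert-butanol as proton source, or by rhodium- or ruthenium-bisphosphine hydrogenation so that the face selectivity can be tuned without the aldol, to give saturated lactone F2. The lactone enolate (LiN(iPr)2, TMSCl, then NBS) is brominated at C5 to bromo lactone F3, and dilute acid returns the ketone in bromo keto lactone F4. SmI2 in THF at −78 °C then makes the samarium enolate at C5 only, which closes ring A through a chelated Reformatsky-type aldol to 14.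

Step 9. The γ-hydroxy ester may close back to lactone 14, with loss of the acrylate alcohol, before it is oxidised. The fallback brings the acrylate in only after C10 has become an alkene; it sets out from 14 and comes back at 21. Me2AlCl and N,O-dimethylhydroxylamine hydrochloride open the lactone to hydroxy N-methoxy-N-methylamide F5. Dess–Martin oxidation gives aldehyde F6 and Wittig methylenation (Ph3P=CH2) gives alkene F7. iBu2AlH at −78 °C reduces the amide to aldehyde F8, which is oxidised at once (NaClO2, NaH2PO4, 2-methylbut-2-ene) to acid F9. Alkylation of F9 with 17 (Cs2CO3, DMF) gives 21.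

Step 12. Ring closure to the seven-membered lactone may be slow, because the ester has to turn into its s-cis rotamer and the acrylate olefin is electron-poor, so oligomerisation may win. The fallback makes the C8=C10 bond by olefination and closes ring C by lactonisation; it sets out from 14 and comes back at 22. KOH and then phenacyl bromide give hydroxy phenacyl ester F10, and Dess–Martin oxidation gives aldehyde F11. Ylide F12, made from 16 and (triphenylphosphoranylidene)ketene, is brominated with NBS to bromo ylide F13 and condensed with F11 to the Z bromo enoate F14. Stille hydroxymethylation as in step 19 gives allylic alcohol F15 with C12 cis to C6. Zn in AcOH removes the phenacyl group to give seco acid F16, and Yamaguchi lactonisation at high dilution gives 22.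

Further compounds
F1 | step 7 | 4-[(3S)-1-(2-{[(4-methoxyphenyl)methoxy]methyl}-1,3-dioxolan-2-yl)-4-methylpentan-3-yl]furan-2(5H)-one | CC(C)[C@H](CCC1(COCc2ccc(OC)cc2)OCCO1)C1=CC(=O)OC1
F2 | step 7 | (4R)-4-[(3S)-1-(2-{[(4-methoxyphenyl)methoxy]methyl}-1,3-dioxolan-2-yl)-4-methylpentan-3-yl]oxolan-2-one | CC(C)[C@H](CCC1(COCc2ccc(OC)cc2)OCCO1)[C@H]1CC(=O)OC1
F3 | step 7 | (4R)-3-bromo-4-[(3S)-1-(2-{[(4-methoxyphenyl)methoxy]methyl}-1,3-dioxolan-2-yl)-4-methylpentan-3-yl]oxolan-2-one (C3 epimers) | CC(C)[C@H](CCC1(COCc2ccc(OC)cc2)OCCO1)[C@H]1C(Br)C(=O)OC1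
F4 | step 7 | (4R)-3-bromo-4-[(3S)-7-[(4-methoxyphenyl)methoxy]-2-methyl-6-oxoheptan-3-yl]oxolan-2-one (C3 epimers) | CC(C)[C@H](CCC(=O)COCc1ccc(OC)cc1)[C@H]1C(Br)C(=O)OC1
F5 | step 9 | (1S,2R,5S,6S)-2-hydroxy-6-(hydroxymethyl)-N-methoxy-2-{[(4-methoxyphenyl)methoxy]methyl}-N-methyl-5-(propan-2-yl)cyclohexane-1-carboxamide | CC(C)[C@@H]1CC[C@](O)(COCc2ccc(OC)cc2)[C@@H](C(=O)N(C)OC)[C@H]1CO
F6 | step 9 | (1S,2R,5S,6S)-6-formyl-2-hydroxy-N-methoxy-2-{[(4-methoxyphenyl)methoxy]methyl}-N-methyl-5-(propan-2-yl)cyclohexane-1-carboxamide | CC(C)[C@@H]1CC[C@](O)(COCc2ccc(OC)cc2)[C@@H](C(=O)N(C)OC)[C@H]1C=O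
F7 | step 9 | (1S,2R,5S,6S)-6-ethenyl-2-hydroxy-N-methoxy-2-{[(4-methoxyphenyl)methoxy]methyl}-N-methyl-5-(propan-2-yl)cyclohexane-1-carboxamide | CC(C)[C@@H]1CC[C@](O)(COCc2ccc(OC)cc2)[C@@H](C(=O)N(C)OC)[C@H]1C=C
F8 | step 9 | (1S,2R,5S,6S)-6-ethenyl-2-hydroxy-2-{[(4-methoxyphenyl)methoxy]methyl}-5-(propan-2-yl)cyclohexane-1-carbaldehyde | CC(C)[C@@H]1CC[C@](O)(COCc2ccc(OC)cc2)[C@@H](C=O)[C@H]1C=C
F9 | step 9 | (1S,2R,5S,6S)-6-ethenyl-2-hydroxy-2-{[(4-methoxyphenyl)methoxy]methyl}-5-(propan-2-yl)cyclohexane-1-carboxylic acid | CC(C)[C@@H]1CC[C@](O)(COCc2ccc(OC)cc2)[C@@H](C(=O)O)[C@H]1C=C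
F10 | step 12 | 2-oxo-2-phenylethyl (1S,2R,5S,6S)-2-hydroxy-6-(hydroxymethyl)-2-{[(4-methoxyphenyl)methoxy]methyl}-5-(propan-2-yl)cyclohexane-1-carboxylate | CC(C)[C@@H]1CC[C@](O)(COCc2ccc(OC)cc2)[C@@H](C(=O)OCC(=O)c2ccccc2)[C@H]1CO
F11 | step 12 | 2-oxo-2-phenylethyl (1S,2R,5S,6S)-6-formyl-2-hydroxy-2-{[(4-methoxyphenyl)methoxy]methyl}-5-(propan-2-yl)cyclohexane-1-carboxylate | CC(C)[C@@H]1CC[C@](O)(COCc2ccc(OC)cc2)[C@@H](C(=O)OCC(=O)c2ccccc2)[C@H]1C=O
F12 | step 12 | 2-(trimethylsilyl)ethyl (triphenylphosphoranylidene)acetate | C[Si](C)(C)CCOC(=O)C=P(c1ccccc1)(c1ccccc1)c1ccccc1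
F13 | step 12 | 2-(trimethylsilyl)ethyl bromo(triphenylphosphoranylidene)acetate | C[Si](C)(C)CCOC(=O)C(Br)=P(c1ccccc1)(c1ccccc1)c1ccccc1
F14 | step 12 | 2-oxo-2-phenylethyl (1S,2R,5S,6S)-6-[(1Z)-2-bromo-3-oxo-3-[2-(trimethylsilyl)ethoxy]prop-1-en-1-yl]-2-hydroxy-2-{[(4-methoxyphenyl)methoxy]methyl}-5-(propan-2-yl)cyclohexane-1-carboxylate | CC(C)[C@@H]1CC[C@](O)(COCc2ccc(OC)cc2)[C@@H](C(=O)OCC(=O)c2ccccc2)[C@H]1/C=C(\Br)C(=O)OCC[Si](C)(C)C
F15 | step 12 | 2-oxo-2-phenylethyl (1S,2R,5S,6R)-2-hydroxy-6-[(1E)-2-(hydroxymethyl)-3-oxo-3-[2-(trimethylsilyl)ethoxy]prop-1-en-1-yl]-2-{[(4-methoxyphenyl)methoxy]methyl}-5-(propan-2-yl)cyclohexane-1-carboxylate | CC(C)[C@@H]1CC[C@](O)(COCc2ccc(OC)cc2)[C@@H](C(=O)OCC(=O)c2ccccc2)[C@H]1/C=C(\CO)C(=O)OCC[Si](C)(C)C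
F16 | step 12 | (1S,2R,5S,6R)-2-hydroxy-6-[(1E)-2-(hydroxymethyl)-3-oxo-3-[2-(trimethylsilyl)ethoxy]prop-1-en-1-yl]-2-{[(4-methoxyphenyl)methoxy]methyl}-5-(propan-2-yl)cyclohexane-1-carboxylic acid | CC(C)[C@@H]1CC[C@](O)(COCc2ccc(OC)cc2)[C@@H](C(=O)O)[C@H]1/C=C(\CO)C(=O)OCC[Si](C)(C)C
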